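## Retrosynthetic overview

1. The C1'–C2' bond is cut. The carbinol carbon comes from 8-formyl-7-methoxycoumarin. The aryloxy-bearing carbon comes from a γ-(flavon-7-yloxy)-β-methylallyl chromium(III) species, an α-oxy allyl anion equivalent in which a normally electrophilic O-bearing carbon acts as the nucleophile. This step joins the two halves and sets both stereocentres.
2. The allylchromium is generated by allylic C–H abstraction from the 7-O-methallyl ether of the flavone, which comes from the 5,7-dihydroxyflavone and methallyl chloride.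
3. The 6- and 8-methoxy groups of the flavone come from 6,8-dibromination and copper-catalysed methoxylation of 5,7-dihydroxy-3,4'-dimethoxyflavone.
4. Only one ring is built: the pyran-4-one ring of the flavone, by Allan–Robinson condensation on ω-methoxyphloroacetophenone. The A and B rings and the coumarin are bought.
5. The aldehyde comes from umbelliferone by C8 formylation and O-methylation.

Assumption: 2-methoxy-1-(2,4,6-trihydroxyphenyl)ethanone (1) is taken as a catalogue starting material.
Assumption: the enantiomer of the chiral chromium catalyst in step 7 is chosen so that the (1R,2S) anti product is formed, as checked in the first run.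

## Route

Step 1
Reactants: 1 2-methoxy-1-(2,4,6-trihydroxyphenyl)ethanone; 2 4-methoxybenzoic anhydride
Product: 4 5,7-dihydroxy-3-methoxy-2-(4-methoxyphenyl)-4H-chromen-4-one, via bis(4-methoxybenzoate) ester 3 (not isolated)
Conditions: 2 (4 equiv), Et3N, 165 °C; then KOH, aq. EtOH, reflux; then HCl
Reagents that add atoms: none
Why: Allan–Robinson condensation, in which O-acylation, base-mediated acyl transfer to the α-methoxy ketone carbon and cyclodehydration build the 3-methoxypyran-4-one ring, and alkaline hydrolysis then removes the phenolic 4-methoxybenzoates; no stereocentre is formed.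

Step 2
Reactants: 4 5,7-dihydroxy-3-methoxy-2-(4-methoxyphenyl)-4H-chromen-4-one
Product: 5 6,8-dibromo-5,7-dihydroxy-3-methoxy-2-(4-methoxyphenyl)-4H-chromen-4-one
Conditions: Br2 (2.05 equiv), AcOH, 20 °C
Reagents that add atoms: bromine BrBr
Why: Electrophilic aromatic bromination stops at the 6,8-dibromide because C6 and C8 of the phloroglucinol-type A ring are far more reactive than the chromone-deactivated anisyl B ring.

Step 3
Reactants: 5 6,8-dibromo-5,7-dihydroxy-3-methoxy-2-(4-methoxyphenyl)-4H-chromen-4-one
Product: 6 5,7-dihydroxy-3,6,8-trimethoxy-2-(4-methoxyphenyl)-4H-chromen-4-one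
Conditions: NaOMe (excess), CuBr (cat.), DMF–MeOH, 110 °C
Reagents that add atoms: sodium methoxide [Na+].[O-]C
Why: Ullmann-type copper-catalysed methoxylation of aryl bromides tolerates ortho-phenoxides (as in the bromovanillin to syringaldehyde conversion), and any base-induced Wessely–Moser ring opening and reclosure is degenerate because C6 and C8 carry the same group.

Step 4
Reactants: 6 5,7-dihydroxy-3,6,8-trimethoxy-2-(4-methoxyphenyl)-4H-chromen-4-one; 7 3-chloro-2-methylprop-1-ene
Product: 8 5-hydroxy-3,6,8-trimethoxy-2-(4-methoxyphenyl)-7-[(2-methylprop-2-en-1-yl)oxy]-4H-chromen-4-one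
Conditions: K2CO3 (1.2 equiv), KI (cat.), DMF, 50 °C
Reagents that add atoms: none
Why: Williamson ether synthesis is selective for the acidic 7-OH because the 5-OH is held in a hydrogen bond to the C4 carbonyl, and the product cannot undergo Claisen rearrangement because both ortho positions are substituted.

Step 5
Reactants: 9 7-hydroxy-2H-chromen-2-one (umbelliferone)
Product: 11 7-hydroxy-2-oxo-2H-chromene-8-carbaldehyde, via 8-iminomethyl aldimine 10 (not isolated)
Conditions: hexamethylenetetramine, TFA, 90 °C; then aq. HCl, 60 °C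
Reagents that add atoms: hexamethylenetetramine C1N2CN3CN1CN(C2)C3; water O
Why: Duff formylation aminomethylates C8 (ortho to the phenol and the most nucleophilic position of 7-hydroxycoumarin), an internal redox gives the aldimine, and aqueous acid hydrolyses it to the aldehyde.

Step 6
Reactants: 11 7-hydroxy-2-oxo-2H-chromene-8-carbaldehyde
Product: 12 7-methoxy-2-oxo-2H-chromene-8-carbaldehyde
Conditions: MeI, K2CO3, acetone, reflux
Reagents that add atoms: iodomethane CI
Why: Williamson O-methylation of the phenol proceeds under mild carbonate conditions that leave the aldehyde and the lactone untouched.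

Step 7
Reactants: 8 5-hydroxy-3,6,8-trimethoxy-2-(4-methoxyphenyl)-7-[(2-methylprop-2-en-1-yl)oxy]-4H-chromen-4-one; 12 7-methoxy-2-oxo-2H-chromene-8-carbaldehyde
Product: 14 5-hydroxy-7-{[(1R,2S)-1-hydroxy-1-(7-methoxy-2-oxo-2H-chromen-8-yl)-3-methylbut-3-en-2-yl]oxy}-3,6,8-trimethoxy-2-(4-methoxyphenyl)-4H-chromen-4-one, via γ-aryloxyallylchromium(III) species 13 (not isolated)
Conditions: 12 (2 equiv), CrCl3·3THF (10 mol %), cyclopropylidene-bridged inda-BOX (11 mol %, enantiomer chosen for the configuration of 14), 9-mesityl-10-methylacridinium perchlorate (5 mol %), thiophosphoric imide HAT co-catalyst (10 mol %), Mg(ClO4)2 (1 equiv), CH2Cl2, 430 nm LEDs, rt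
Reagents that add atoms: none
Why: Proposed new method: the excited acridinium oxidises the thiophosphoric imide to a sulfur radical that abstracts the weakest and most hydridic C–H of 8 (the O–CH2, which is both allylic and α to oxygen), Cr(II) traps the resulting α-aryloxy-2-methylallyl radical at its CH2 end to give the (E)-γ-aryloxyallylchromium(III) 13, whose oxygen-bearing carbon (normally an acceptor centre) adds as a nucleophile to the carbonyl carbon of 12 through a closed Zimmerman–Traxler chair with the aryloxy group and the coumarinyl group pseudo-equatorial, which gives the anti (erythro) relationship, while the chiral bis(oxazoline) on chromium directs attack to the Si face of the aldehyde, which gives (1R,2S); organochromium reagents add to aldehydes in preference to the flavone ketone, the lactone and the hydrogen-bonded 5-OH, Mg(II) is expected to occupy the 5-hydroxy-4-keto chelating site, and the step is redox-neutral with no by-product; the closest known reactions are the photoredox/chromium dual-catalytic allylation of aldehydes by allylic C–H abstraction from alkenes (enantioselective with Cr/bis(oxazoline)), its enol-ether variant that gives anti 1,2-diol monoethers, and the stoichiometric Nozaki–Hiyama–Kishi addition of γ-alkoxyallylchromium reagents.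

## Compound list

1 | 2-methoxy-1-(2,4,6-trihydroxyphenyl)ethanone | COCC(=O)c1c(O)cc(O)cc1O | starting material
2 | 4-methoxybenzoic anhydride | COc1ccc(cc1)C(=O)OC(=O)c1ccc(OC)cc1 | starting material
3 | 3-methoxy-2-(4-methoxyphenyl)-4-oxo-4H-chromene-5,7-diyl bis(4-methoxybenzoate) | COc1ccc(cc1)C(=O)Oc1cc(OC(=O)c2ccc(OC)cc2)c2c(=O)c(OC)c(-c3ccc(OC)cc3)oc2c1 | intermediate
4 | 5,7-dihydroxy-3-methoxy-2-(4-methoxyphenyl)-4H-chromen-4-one | COc1ccc(cc1)-c1oc2cc(O)cc(O)c2c(=O)c1OC | intermediate
5 | 6,8-dibromo-5,7-dihydroxy-3-methoxy-2-(4-methoxyphenyl)-4H-chromen-4-one | COc1ccc(cc1)-c1oc2c(Br)c(O)c(Br)c(O)c2c(=O)c1OC | intermediate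
6 | 5,7-dihydroxy-3,6,8-trimethoxy-2-(4-methoxyphenyl)-4H-chromen-4-one | COc1ccc(cc1)-c1oc2c(OC)c(O)c(OC)c(O)c2c(=O)c1OC | intermediate
7 | 3-chloro-2-methylprop-1-ene (methallyl chloride) | CC(=C)CCl | starting material
8 | 5-hydroxy-3,6,8-trimethoxy-2-(4-methoxyphenyl)-7-[(2-methylprop-2-en-1-yl)oxy]-4H-chromen-4-one | C=C(C)COc1c(OC)c(O)c2c(=O)c(OC)c(-c3ccc(OC)cc3)oc2c1OC | intermediate
9 | 7-hydroxy-2H-chromen-2-one (umbelliferone) | O=c1ccc2ccc(O)cc2o1 | starting material
10 | 7-hydroxy-8-(iminomethyl)-2H-chromen-2-one (Duff aldimine, present as its salt) | N=Cc1c(O)ccc2ccc(=O)oc12 | intermediate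
11 | 7-hydroxy-2-oxo-2H-chromene-8-carbaldehyde | O=Cc1c(O)ccc2ccc(=O)oc12 | intermediate
12 | 7-methoxy-2-oxo-2H-chromene-8-carbaldehyde | O=Cc1c(OC)ccc2ccc(=O)oc12 | intermediate
13 | (E)-3-{[5-hydroxy-3,6,8-trimethoxy-2-(4-methoxyphenyl)-4-oxo-4H-chromen-7-yl]oxy}-2-methylprop-2-en-1-ylchromium(III) dichloride (bis(oxazoline) ligand on Cr omitted) | Cl[Cr](Cl)C/C(C)=C/Oc1c(OC)c(O)c2c(=O)c(OC)c(-c3ccc(OC)cc3)oc2c1OC | intermediate
14 | 5-hydroxy-7-{[(1R,2S)-1-hydroxy-1-(7-methoxy-2-oxo-2H-chromen-8-yl)-3-methylbut-3-en-2-yl]oxy}-3,6,8-trimethoxy-2-(4-methoxyphenyl)-4H-chromen-4-one | C=C(C)[C@H](Oc1c(OC)c(O)c2c(=O)c(OC)c(-c3ccc(OC)cc3)oc2c1OC)[C@H](O)c1c(OC)ccc2ccc(=O)oc12 | target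

## Step count and risk

Total step count: 7.
Longest linear sequence: 5 steps (steps 1, 2, 3, 4 and 7); steps 5 and 6 form the second branch.

The three steps most likely to fail:

Step 7 (most risky). The C–H abstraction, radical capture and asymmetric addition have not been run on an aryl methallyl ether, the ether is the limiting partner rather than the excess one, the 5-hydroxy-4-keto unit of 8 can bind chromium in competition with the chiral ligand, and the product carries a new weak C–H that could react further. The fallback sets out from 8 and comes back at 14. Radical bromination of 8 at the same O–CH2 position (NBS, cat. AIBN, PhCF3, 60 °C), followed by allylic transposition, gives 7-{[(E)-3-bromo-2-methylprop-1-en-1-yl]oxy}-5-hydroxy-3,6,8-trimethoxy-2-(4-methoxyphenyl)-4H-chromen-4-one F1, which is used crude. A stoichiometric Nozaki–Hiyama–Kishi reaction of F1 with 12 (CrCl2 3 equiv, the same bis(oxazoline) 3.3 equiv, again of the required handedness, THF, 0 °C) then forms the same allylchromium by two-electron reduction of the C–Br bond, without light or a hydrogen-atom-transfer catalyst, and gives 14 with the same anti selectivity.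

Step 3. Double copper-mediated methoxylation next to two phenoxides can stall at the mono-ether or give hydrodebromination. The fallback sets out from 4 and comes back at 6, and installs the two oxygens by oxidation instead of C–O coupling. Double Duff formylation of 4 (hexamethylenetetramine, TFA, then aq. HCl) gives 5,7-dihydroxy-3-methoxy-2-(4-methoxyphenyl)-4-oxo-4H-chromene-6,8-dicarbaldehyde F2. Dakin oxidation (H2O2, NaOH, 0 °C) gives 5,6,7,8-tetrahydroxy-3-methoxy-2-(4-methoxyphenyl)-4H-chromen-4-one F3, which is air-sensitive and is methylated at once (Me2SO4, K2CO3, acetone) to 3,5,6,7,8-pentamethoxy-2-(4-methoxyphenyl)-4H-chromen-4-one F4. Anhydrous AlBr3 in MeCN then cleaves the chelating 5-OMe and the 7-OMe (twisted out of plane between two methoxy groups and para to the carbonyl) to give 6; the selectivity of this last step rests on my recollection of selective demethylations in this flavone series and would need checking.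

Step 5. The Duff reaction on umbelliferone is often low-yielding and can give some C6 isomer. The fallback sets out from 9 and comes back at 12, and makes the C8–CHO bond by cross-coupling. Iodination of 9 (I2, KI, aq. NH3) gives 7-hydroxy-8-iodo-2H-chromen-2-one F5. Methylation (MeI, K2CO3, acetone) gives 8-iodo-7-methoxy-2H-chromen-2-one F6. Palladium-catalysed reductive carbonylation (Pd(OAc)2, dppp, CO 1 atm, HCO2Na, DMF, 90 °C) then gives 12.

## Further compounds

F1 | step 7 | 7-{[(E)-3-bromo-2-methylprop-1-en-1-yl]oxy}-5-hydroxy-3,6,8-trimethoxy-2-(4-methoxyphenyl)-4H-chromen-4-one | BrC/C(C)=C/Oc1c(OC)c(O)c2c(=O)c(OC)c(-c3ccc(OC)cc3)oc2c1OC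
F2 | step 3 | 5,7-dihydroxy-3-methoxy-2-(4-methoxyphenyl)-4-oxo-4H-chromene-6,8-dicarbaldehyde | COc1ccc(cc1)-c1oc2c(C=O)c(O)c(C=O)c(O)c2c(=O)c1OC
F3 | step 3 | 5,6,7,8-tetrahydroxy-3-methoxy-2-(4-methoxyphenyl)-4H-chromen-4-one | COc1ccc(cc1)-c1oc2c(O)c(O)c(O)c(O)c2c(=O)c1OC
F4 | step 3 | 3,5,6,7,8-pentamethoxy-2-(4-methoxyphenyl)-4H-chromen-4-one | COc1ccc(cc1)-c1oc2c(OC)c(OC)c(OC)c(OC)c2c(=O)c1OC
F5 | step 5 | 7-hydroxy-8-iodo-2H-chromen-2-one | O=c1ccc2ccc(O)c(I)c2o1
F6 | step 5 | 8-iodo-7-methoxy-2H-chromen-2-one | COc1ccc2ccc(=O)oc2c1I
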